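All constants are those of an exercise; the run is a simulation.

I began with the easy step, which was to list the ways the starting material leaves this flask.

    intermediate B → target (k1 = 0.010 min⁻¹)
    intermediate A ⇌ intermediate C (K2 = 0.98, k2 = 0.0015 min⁻¹)
    starting material → side product (k3 = 0.016 min⁻¹)
    starting material + partner ⇌ intermediate A (K4 = 0.37 M⁻¹, k4 = 2.1 × 10⁻⁴ M⁻¹ min⁻¹)
    2 starting material → homo dimer (k5 = 4.6 × 10⁻⁶ M⁻¹ min⁻¹)
    partner + intermediate A → intermediate B (k6 = 0.0073 M⁻¹ min⁻¹)

starting material 0.99 M; partner 1.09 M; time 15 d

- in percentages every species weighs as the starting material in it: one homo dimer counts as two
- for a step with 2 of a species take k times the square, and two of it per event
- the reaction counts as stopped when no species that holds the starting material changes by six tenths of a point or more over the second half of the time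
- run time (flask): 15 d

1. at 15 d, what has stopped the reaction, if anything has (all of the starting material has reacted / forward and back rates have come level / the partner has run out first / it is still moving)
2. share of the starting material used up at 15 d
3. side product at 15 d, in percent of the starting material charged

Which way was faster? Alone, the direct step to side product halved the starting material in 0.72 h, while the forward step with partner to intermediate A took 2.1 d with the partner as charged, so the direct step was the faster, by a factor of 70 at the start. The step to homo dimer, at 9.11 × 10⁻⁶ min⁻¹ with the charge whole, was far slower than the direct step's 0.016 min⁻¹, so I dropped it.

Did the partner then change? Taking two partner for each starting material diverted, I reckoned the loss at 2.56% of the partner charge. I therefore froze the partner at its charge, which made the partner step pseudo-first-order with constant 2.29 × 10⁻⁴ min⁻¹. The split was then 98.6% to side product. This is the side-product share, the direct constant over the sum of itself and the frozen partner constant.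

Was there time? The half-life of 0.72 h was short against 15 d, so I expected the starting material to be used up and the side product to stand at the share.

The forecast said all of the starting material has reacted, with 100% used and 98.6% side product, the diverted part being one that “mostly drains irreversibly through B to target”.

The flask gave all of the starting material has reacted, with 100% used and 98.7% side product, 0.100 percentage points from the share. For the neighbouring flask, with 1.9 M of partner, I reckoned a share of 97.6%, which left 2.40% for the partner route. In that neighbour flask the partner kept 98% of its charge and starting material ran out first, with 0% left. At 15.0 d that neighbour flask held 97.7% side product and 2.32% target.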